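**Retrosynthetic overview**
- The sulfide bridge is cut first: both C–S bonds and both sulfur-bearing stereocentres come from one radical chain double hydrothiolation, in which a single H2S joins two molecules of the silyl-protected (E)-enone macrolide.
- The two 12-membered lactone rings are identical, so the ring is made once as a monomer, before the union. Ring closure is a Yamaguchi lactonisation of an (E)-4-oxo-2-enoic seco acid.
- The ene-dione acid is unmasked from a 2-substituted furan (oxidative ring opening, Z→E isomerisation, Pinnick oxidation).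
- The methyl carbinol comes from (R)-2-methyloxirane; the carbinol next to the ketone comes from asymmetric transfer hydrogenation of a 2-furyl ketone built from 1-bromo-4-chlorobutane and furan-2-carbonitrile.

Assumption: the sulfur radical attacks the exposed face of the 12-membered (E)-enone, so that each new C–S stereocentre is (S) as in the natural product; this is not proven and is the main stereochemical risk.

**Step 1**
Reactants: 1 1-bromo-4-chlorobutane; 2 furan-2-carbonitrile
Product: 6 5-chloro-1-(furan-2-yl)pentan-1-one, via 4-chlorobutylmagnesium bromide 3 (not isolated), via bromomagnesium ketimine 4 (not isolated), via free ketimine 5 (not isolated)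
Conditions: Mg, THF, 0–15 °C; then 2, THF, 0 °C to rt; 2 M aq HCl, rt
Reagents that add atoms: water, O
Why: Mg inserts only into the C–Br bond, and Grignard addition to the nitrile stops at the ketimine salt (no over-addition), which aqueous acid protonates to the ketimine and hydrolyses to the ketone.

**Step 2**
Reactants: 6 5-chloro-1-(furan-2-yl)pentan-1-one
Product: 7 (1S)-5-chloro-1-(furan-2-yl)pentan-1-ol
Conditions: RuCl[(S,S)-TsDPEN](p-cymene) (1 mol %), HCO2H/Et3N (5:2), rt
Reagents that add atoms: none
Why: Noyori asymmetric transfer hydrogenation, in which the furyl group takes the aryl position in the CH/π-controlled transition state, so the (S,S) catalyst delivers hydride to give the (S)-carbinol, as for aryl alkyl ketones.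

**Step 3**
Reactants: 7 (1S)-5-chloro-1-(furan-2-yl)pentan-1-ol
Product: 8 tert-butyl{[(1S)-5-chloro-1-(furan-2-yl)pentyl]oxy}dimethylsilane
Conditions: TBSCl, imidazole, DMF, rt
Reagents that add atoms: tert-butyldimethylsilyl chloride, CC(C)(C)[Si](C)(C)Cl
Why: Standard silylation; the ether blocks Achmatowicz-type participation of this hydroxyl in step 5 and keeps it out of the lactonisation.

**Step 4**
Reactants: 8 tert-butyl{[(1S)-5-chloro-1-(furan-2-yl)pentyl]oxy}dimethylsilane; 9 (R)-2-methyloxirane
Product: 11 (2R,8S)-8-[(tert-butyldimethylsilyl)oxy]-8-(furan-2-yl)octan-2-ol, via alkylmagnesium chloride 10 (not isolated)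
Conditions: Mg, I2 (cat.), THF, reflux; then CuI (10 mol %), 9, THF, −30 to 0 °C; aq NH4Cl
Reagents that add atoms: none
Why: Copper-catalysed Grignard opening of the epoxide at its unsubstituted carbon (SN2) leaves the epoxide stereocentre untouched, so the (R)-methyl carbinol is taken directly from the chiral pool.

**Step 5**
Reactants: 11 (2R,8S)-8-[(tert-butyldimethylsilyl)oxy]-8-(furan-2-yl)octan-2-ol
Product: 14 (2E,5S,11R)-5-[(tert-butyldimethylsilyl)oxy]-11-hydroxy-4-oxododec-2-enoic acid, via (Z)-4-oxoenal 12 (not isolated), via (E)-4-oxoenal 13 (not isolated)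
Conditions: NBS, NaHCO3, acetone/H2O (10:1), −15 °C; pyridine, rt; then NaClO2, NaH2PO4, 2-methyl-2-butene, t-BuOH/H2O, 0 °C
Reagents that add atoms: water, O; sodium chlorite, [Na+].[O-]Cl=O
Why: Bromonium-induced oxidative ring opening of the 2-substituted furan (a masked 4-oxo-2-enoic acid) gives the (Z)-keto-enal, pyridine isomerises it to the (E)-isomer, and Pinnick oxidation gives the acid without touching the silyl ether or either stereocentre.

**Step 6**
Reactants: 14 (2E,5S,11R)-5-[(tert-butyldimethylsilyl)oxy]-11-hydroxy-4-oxododec-2-enoic acid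
Product: 16 (3E,6S,12R)-6-[(tert-butyldimethylsilyl)oxy]-12-methyl-1-oxacyclododec-3-ene-2,5-dione, via mixed anhydride 15 (not isolated)
Conditions: 2,4,6-Cl3C6H2COCl, Et3N, THF, rt; then slow addition to DMAP, toluene, 80 °C (2 mM)
Reagents that add atoms: none
Why: Yamaguchi macrolactonisation by acyl transfer to the only free hydroxyl (the other is silylated, and the E-alkene excludes any small-ring lactone), with retention at the carbinol carbon.

**Step 7**
Reactants: 16 (3E,6S,12R)-6-[(tert-butyldimethylsilyl)oxy]-12-methyl-1-oxacyclododec-3-ene-2,5-dione (two molecules)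
Product: 18 (3S,6S,12R)-6-[(tert-butyldimethylsilyl)oxy]-3-{[(3S,6S,12R)-6-[(tert-butyldimethylsilyl)oxy]-12-methyl-2,5-dioxo-1-oxacyclododecan-3-yl]sulfanyl}-12-methyl-1-oxacyclododecane-2,5-dione, via macrocyclic thiol 17 (not isolated)
Conditions: H2S (0.5 equiv, 0.8 M in THF), Et3B (10 mol %, in portions), trace air, THF, −20 to 0 °C
Reagents that add atoms: hydrogen sulfide, S
Why: Proposed new method: a radical thiol–ene chain (closest known reaction type: anti-Markovnikov radical hydrothiolation of alkenes with H2S, which gives symmetrical sulfides by double addition) in which HS• adds reversibly to the ene-dione and the adduct with sulfur α to the lactone carbonyl (the more stabilised α-keto radical) is trapped by H transfer from H2S, thiol 17 then re-enters the chain with a second molecule of 16, and attack on the exposed face of each macrocyclic enone (substrate control, see assumption) sets both new (S) centres without any base that could epimerise the α-silyloxy ketone.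

**Step 8**
Reactants: 18 bis(tert-butyldimethylsilyl) ether of thiocladospolide F (the sulfide from step 7)
Product: 19 thiocladospolide F, (3S,6S,12R)-6-hydroxy-3-{[(3S,6S,12R)-6-hydroxy-12-methyl-2,5-dioxo-1-oxacyclododecan-3-yl]sulfanyl}-12-methyl-1-oxacyclododecane-2,5-dione
Conditions: HF·pyridine, THF/pyridine, 0 °C to rt
Reagents that add atoms: none
Why: Fluoride-mediated desilylation under weakly acidic, base-free conditions cleaves both silyl ethers without retro-thia-Michael cleavage or epimerisation at the C–S and acyloin centres.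

**Compound list**
1 | 1-bromo-4-chlorobutane | ClCCCCBr | starting material
2 | furan-2-carbonitrile | N#Cc1ccco1 | starting material
3 | 4-chlorobutylmagnesium bromide | ClCCCC[Mg]Br | intermediate (not isolated)
4 | bromo{[5-chloro-1-(furan-2-yl)pentylidene]amino}magnesium | ClCCCCC(=N[Mg]Br)c1ccco1 | intermediate (not isolated)
5 | 5-chloro-1-(furan-2-yl)pentan-1-imine (present as its iminium salt in the acid) | ClCCCCC(=N)c1ccco1 | intermediate (not isolated)
6 | 5-chloro-1-(furan-2-yl)pentan-1-one | ClCCCCC(=O)c1ccco1 | intermediate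
7 | (1S)-5-chloro-1-(furan-2-yl)pentan-1-ol | O[C@@H](CCCCCl)c1ccco1 | intermediate
8 | tert-butyl{[(1S)-5-chloro-1-(furan-2-yl)pentyl]oxy}dimethylsilane | CC(C)(C)[Si](C)(C)O[C@@H](CCCCCl)c1ccco1 | intermediate
9 | (R)-2-methyloxirane | C[C@@H]1CO1 | starting material
10 | chloro[(5S)-5-[(tert-butyldimethylsilyl)oxy]-5-(furan-2-yl)pentyl]magnesium | CC(C)(C)[Si](C)(C)O[C@@H](CCCC[Mg]Cl)c1ccco1 | intermediate (not isolated)
11 | (2R,8S)-8-[(tert-butyldimethylsilyl)oxy]-8-(furan-2-yl)octan-2-ol | C[C@@H](O)CCCCC[C@H](O[Si](C)(C)C(C)(C)C)c1ccco1 | intermediate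
12 | (2Z,5S,11R)-5-[(tert-butyldimethylsilyl)oxy]-11-hydroxy-4-oxododec-2-enal | C[C@@H](O)CCCCC[C@H](O[Si](C)(C)C(C)(C)C)C(=O)/C=C\C=O | intermediate (not isolated)
13 | (2E,5S,11R)-5-[(tert-butyldimethylsilyl)oxy]-11-hydroxy-4-oxododec-2-enal | C[C@@H](O)CCCCC[C@H](O[Si](C)(C)C(C)(C)C)C(=O)/C=C/C=O | intermediate (not isolated)
14 | (2E,5S,11R)-5-[(tert-butyldimethylsilyl)oxy]-11-hydroxy-4-oxododec-2-enoic acid | C[C@@H](O)CCCCC[C@H](O[Si](C)(C)C(C)(C)C)C(=O)/C=C/C(=O)O | intermediate
15 | (2E,5S,11R)-5-[(tert-butyldimethylsilyl)oxy]-11-hydroxy-4-oxododec-2-enoic 2,4,6-trichlorobenzoic anhydride | C[C@@H](O)CCCCC[C@H](O[Si](C)(C)C(C)(C)C)C(=O)/C=C/C(=O)OC(=O)c1c(Cl)cc(Cl)cc1Cl | intermediate (not isolated)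
16 | (3E,6S,12R)-6-[(tert-butyldimethylsilyl)oxy]-12-methyl-1-oxacyclododec-3-ene-2,5-dione | C[C@@H]1CCCCC[C@H](O[Si](C)(C)C(C)(C)C)C(=O)/C=C/C(=O)O1 | intermediate
17 | (3S,6S,12R)-6-[(tert-butyldimethylsilyl)oxy]-12-methyl-3-sulfanyl-1-oxacyclododecane-2,5-dione | C[C@@H]1CCCCC[C@H](O[Si](C)(C)C(C)(C)C)C(=O)C[C@H](S)C(=O)O1 | intermediate (not isolated)
18 | (3S,6S,12R)-6-[(tert-butyldimethylsilyl)oxy]-3-{[(3S,6S,12R)-6-[(tert-butyldimethylsilyl)oxy]-12-methyl-2,5-dioxo-1-oxacyclododecan-3-yl]sulfanyl}-12-methyl-1-oxacyclododecane-2,5-dione | C[C@@H]1CCCCC[C@H](O[Si](C)(C)C(C)(C)C)C(=O)C[C@H](S[C@H]2CC(=O)[C@@H](O[Si](C)(C)C(C)(C)C)CCCCC[C@@H](C)OC2=O)C(=O)O1 | intermediate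
19 | thiocladospolide F | C[C@@H]1CCCCC[C@H](O)C(=O)C[C@H](S[C@H]2CC(=O)[C@@H](O)CCCCC[C@@H](C)OC2=O)C(=O)O1 | target

**Totals**
Total step count: 8. Longest linear sequence: 8.

**Three steps most likely to fail**

Step 7 (radical double hydrothiolation). The risks are sulfur adding at the wrong alkene carbon, the wrong face, or mono-addition only. The fallback sets out from 16 and replaces the radical chain by a stepwise polar sequence. Thioacetic acid with catalytic Et3N in CH2Cl2 at −20 °C adds in the conjugate sense, β to the ketone only, to give S-[(3S,6S,12R)-6-[(tert-butyldimethylsilyl)oxy]-12-methyl-2,5-dioxo-1-oxacyclododecan-3-yl] ethanethioate F1, whose epimers can be separated. Hydrazine acetate in DMF at 0 °C then frees thiol 17, and Et3N-catalysed thia-Michael addition of 17 to a second equivalent of 16 comes back to the route at 18.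

Step 6 (Yamaguchi lactonisation). The ene-dione acid is sensitive to Et3N/DMAP and a 12-membered ring closes slowly. The fallback sets out from 11 and forms the ring C–O bond by carboxylate alkylation instead of acyl transfer. Appel bromination (CBr4, PPh3, CH2Cl2, 0 °C, inversion) gives {[(1S,7S)-7-bromo-1-(furan-2-yl)octyl]oxy}(tert-butyl)dimethylsilane F2. The furan oxidation sequence of step 5 converts it into (2E,5S,11S)-11-bromo-5-[(tert-butyldimethylsilyl)oxy]-4-oxododec-2-enoic acid F3. Cs2CO3 in DMF at high dilution (rt to 40 °C) then closes the ring by intramolecular SN2 with a second inversion, restoring the (R) centre and coming back at 16.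

Step 5 (furan oxidation). The risks are over-bromination, incomplete Z→E isomerisation and loss of the keto-enal. The fallback sets out from 11 and uses singlet oxygen: O2, tetraphenylporphyrin, hν, iPr2NEt, CH2Cl2, −78 °C ([4+2] endoperoxide, then Kornblum–DeLaMare fragmentation). This gives the (Z)-acid as its cyclic pseudo-acid 5-[(1S,7R)-1-[(tert-butyldimethylsilyl)oxy]-7-hydroxyoctyl]-5-hydroxyfuran-2(5H)-one F4. Catalytic I2 under visible light (or warm pyridine) opens and isomerises it to the (E)-acid, coming back at 14.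

**Further compounds**
F1 | step 7 | S-[(3S,6S,12R)-6-[(tert-butyldimethylsilyl)oxy]-12-methyl-2,5-dioxo-1-oxacyclododecan-3-yl] ethanethioate | C[C@@H]1CCCCC[C@H](O[Si](C)(C)C(C)(C)C)C(=O)C[C@H](SC(C)=O)C(=O)O1
F2 | step 6 | {[(1S,7S)-7-bromo-1-(furan-2-yl)octyl]oxy}(tert-butyl)dimethylsilane | C[C@H](Br)CCCCC[C@H](O[Si](C)(C)C(C)(C)C)c1ccco1
F3 | step 6 | (2E,5S,11S)-11-bromo-5-[(tert-butyldimethylsilyl)oxy]-4-oxododec-2-enoic acid | C[C@H](Br)CCCCC[C@H](O[Si](C)(C)C(C)(C)C)C(=O)/C=C/C(=O)O
F4 | step 5 | 5-[(1S,7R)-1-[(tert-butyldimethylsilyl)oxy]-7-hydroxyoctyl]-5-hydroxyfuran-2(5H)-one (both hemiketal epimers) | C[C@@H](O)CCCCC[C@H](O[Si](C)(C)C(C)(C)C)C1(O)C=CC(=O)O1
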